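**Plan**
- Retrosynthesis cuts, in this order: the side-chain C=C (Wittig); the C3–H and C6–H bonds (hydride) and the C6–O and C4–O bonds (enolate oxidations), back to a cyclohexenone; then C2–C3 and C1–C6 of the ring (alkyne insertion), leaving a cyclobutanone ([2+2]) and an enyne (Sonogashira).
- Enabling feature: C3–C4–C5–C6, with C5 as the only carbon-branched atom, is a 3-substituted cyclobutanone with its carbonyl at C3; the tetrasubstituted C1=C2 alkene with the heptenyl group on C1 is the alkyne of a conjugated enyne.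
- Forward: the four-membered ring is made first and expanded to the six-membered ring in the key step (the only ring-forming events); oxygen is added at C4, then C6; C3 and C6 are reduced; the side chain is joined last.
- Stereochemistry: C5 from the chiral nickel catalyst; O4 trans to the side chain by Rubottom oxidation; C3 and C6 by bulky-hydride attack opposite their neighbours; alkene geometries from hydrozirconation and a stabilised ylide.

Key step: step 7

Ring numbering throughout is that of the target: C1 carries the heptenyl group, C2 the CH2O group, C5 the side chain. TBS = tert-butyldimethylsilyl, TBDPS = tert-butyldiphenylsilyl.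
Assumption: the sense of induction of a new asymmetric catalysis cannot be predicted, so the ligand enantiomer that gives (5S)-13 is taken to be fixed by a first screen; 17 is drawn as the C6 epimer expected from attack opposite the side chain, and either epimer serves in step 10.

Step 1
Reactants: 1 but-3-en-1-ol
Product: 2 tert-butyl(but-3-en-1-yloxy)dimethylsilane
Conditions: TBSCl, imidazole, CH2Cl2, 0 °C → rt
Reagents that add atoms: tert-butyldimethylsilyl chloride, CC(C)(C)[Si](C)(C)Cl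
Why: Silylation of a primary alcohol gives an ether that should withstand the zinc, nickel and amide-base steps and is later the only primary TBS ether, so it can be removed selectively.

Step 2
Reactants: 2 tert-butyl(but-3-en-1-yloxy)dimethylsilane; 3 trichloroacetyl chloride
Product: 5 rac-2,2-dichloro-3-[2-(TBS-oxy)ethyl]cyclobutan-1-one, via dichloroketene 4 (not isolated)
Conditions: Zn–Cu couple, Et2O/DME, rt, slow addition of 3
Reagents that add atoms: none
Why: Thermal [2+2] cycloaddition of dichloroketene (from zinc dehalogenation of 3) to the terminal alkene joins the ketene carbonyl carbon to the CH2 terminus and tolerates the silyl ether.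

Step 3
Reactants: 5 rac-2,2-dichloro-3-[2-(TBS-oxy)ethyl]cyclobutan-1-one
Product: 6 3-[2-(TBS-oxy)ethyl]cyclobutan-1-one
Conditions: Zn dust, NH4Cl, MeOH, rt
Reagents that add atoms: none
Why: Reductive dehalogenation of the α,α-dichloroketone by zinc leaves the prochiral cyclobutanone, whose mirror plane passes through the carbonyl carbon and the substituted carbon.

Step 4
Reactants: 7 prop-2-yn-1-ol
Product: 8 tert-butyldiphenyl(prop-2-yn-1-yloxy)silane
Conditions: TBDPSCl, imidazole, CH2Cl2, 0 °C → rt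
Reagents that add atoms: tert-butyldiphenylsilyl chloride, CC(C)(C)[Si](Cl)(c1ccccc1)c1ccccc1
Why: Silylation with the acid-stable TBDPS group, which should survive the acidic methanolysis of step 13 and leave with fluoride at the end.

Step 5
Reactants: 9 hept-1-yne
Product: 11 (E)-1-iodohept-1-ene, via alkenylzirconocene chloride 10 (not isolated)
Conditions: Cp2Zr(H)Cl, THF, rt; then I2, 0 °C
Reagents that add atoms: iodine, II; zirconocene chloride hydride, [H][Zr](Cl)(C1C=CC=C1)C1C=CC=C1 (zirconium kept only in 10)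
Why: syn-Hydrozirconation of the terminal alkyne places zirconium on C1 with E geometry, and iodinolysis of the C–Zr bond proceeds with retention.

Step 6
Reactants: 8 tert-butyldiphenyl(prop-2-yn-1-yloxy)silane; 11 (E)-1-iodohept-1-ene
Product: 12 tert-butyl{[(E)-dec-4-en-2-yn-1-yl]oxy}diphenylsilane
Conditions: Pd(PPh3)2Cl2 (2 mol %), CuI (4 mol %), Et3N, THF, rt
Reagents that add atoms: none
Why: Sonogashira coupling of a terminal alkyne with an alkenyl iodide keeps the E geometry and gives the conjugated enyne (a ten-carbon chain).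

Step 7
Reactants: 6 3-[2-(TBS-oxy)ethyl]cyclobutan-1-one; 12 tert-butyl{[(E)-dec-4-en-2-yn-1-yl]oxy}diphenylsilane
Product: 13 (5S)-1-[(E)-hept-1-enyl]-2-[(TBDPS-oxy)methyl]-5-[2-(TBS-oxy)ethyl]cyclohex-1-en-3-one
Conditions: Ni(cod)2 (10 mol %), chiral BINOL-derived phosphoramidite L* (20 mol %), toluene, 60 °C, slow addition of 12
Reagents that add atoms: none
Why: Proposed new method: Ni(0) should couple the ketone carbonyl and the alkyne by oxidative cyclisation to a spiro oxanickelacyclopentene (C2–C3 bond), β-carbon elimination then cleaves the strained C3–C6 bond, and C(sp2)–C(sp3) reductive elimination from the seven-membered nickelacycle forms C1–C6 and releases the cyclohexenone. The closest known reaction type is the Ni(0)/phosphine-catalysed intermolecular insertion of internal alkynes into cyclobutanones (formal [4+2] ring expansion), together with its enantioselective intramolecular versions with chiral phosphorus ligands. The six-membered ring closes by two-carbon expansion of the four-membered ring, the ring-forming event being the reductive elimination at C1–C6. C5 becomes a stereocentre without a bond to it being made: after oxidative cyclisation the two C3–CH2 bonds are enantiotopic, and the chiral ligand on nickel must choose which one is cleaved. The step needs regioselectivity (carbonyl carbon to the alkyne carbon remote from the alkene), which the conjugated alkene should secure by binding nickel so that the metal sits on the alkenyl-bearing carbon, as in nickel-catalysed carbonyl–enyne couplings. Slow addition of 12 should hold back alkyne oligomerisation.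

Step 8
Reactants: 13 (5S)-enone
Product: 15 (4S,5S)-4-(TBS-oxy)-1-[(E)-hept-1-enyl]-2-[(TBDPS-oxy)methyl]-5-[2-(TBS-oxy)ethyl]cyclohex-1-en-3-one (O4 trans to the side chain), via TBS dienol ether 14 (not isolated)
Conditions: LDA, THF, −78 °C, then TBSOTf; crude 14, DMDO, acetone/CH2Cl2, −78 → 0 °C
Reagents that add atoms: tert-butyldimethylsilyl triflate, CC(C)(C)[Si](C)(C)OS(=O)(=O)C(F)(F)F; dimethyldioxirane, CC1(C)OO1
Why: Kinetic deprotonation of the enone at C4 (α′), O-silylation and Rubottom oxidation (epoxidation of the enol ether, then 1,4-silyl shift) should place the silyloxy group at C4 on the face opposite the neighbouring C5 side chain.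

Step 9
Reactants: 15 (4S,5S)-4-silyloxy enone
Product: 17 (4S,5R,6R)-4-(TBS-oxy)-6-hydroxy-1-[(E)-hept-1-enyl]-2-[(TBDPS-oxy)methyl]-5-[2-(TBS-oxy)ethyl]cyclohex-1-en-3-one, via TMS dienol ether 16 (not isolated)
Conditions: LiHMDS, TMSCl, THF, −78 °C; crude 16, DMDO, acetone/CH2Cl2, −78 °C; aq. NaH2PO4 work-up
Reagents that add atoms: dimethyldioxirane, CC1(C)OO1; chlorotrimethylsilane, C[Si](C)(C)Cl (silicon kept only in 16)
Why: With C4 blocked by its silyloxy group, the lithium amide should remove a ring hydrogen at C6 (γ, cis to the carbonyl across C1=C2), and the silyl dienol ether is then oxidised at its C1=C6 bond (vinylogous Rubottom oxidation); the C6 configuration is erased in step 10.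

Step 10
Reactants: 17 γ-hydroxy enone
Product: 18 (4S,5S)-4-(TBS-oxy)-1-[(E)-hept-1-enyl]-2-[(TBDPS-oxy)methyl]-5-[2-(TBS-oxy)ethyl]cyclohex-1-ene-3,6-dione
Conditions: Dess–Martin periodinane, pyridine, CH2Cl2, 0 °C; used without chromatography
Reagents that add atoms: none
Why: Dess–Martin oxidation of the allylic alcohol under buffered, near-neutral conditions should give the enedione without base-induced loss of the β-silyloxy group.

Step 11
Reactants: 18 enedione
Product: 19 (3R,4S,5R,6S)-4-(TBS-oxy)-1-[(E)-hept-1-enyl]-2-[(TBDPS-oxy)methyl]-5-[2-(TBS-oxy)ethyl]cyclohex-1-ene-3,6-diol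
Conditions: L-Selectride (2.5 equiv), THF, −78 °C; H2O quench
Reagents that add atoms: none
Why: Steric-approach-controlled 1,2-reduction by the bulky trialkylborohydride: hydride should enter each carbonyl from the face opposite the substituent on its sp3 neighbour (anti to OTBS at C3, anti to the side chain at C6), giving the 3,4-cis and 5,6-cis alcohols, while the tetrasubstituted C1=C2 bond resists conjugate reduction.

Step 12
Reactants: 19 diol
Product: 20 (3R,4S,5R,6S)-3,6-diacetoxy-4-(TBS-oxy)-1-[(E)-hept-1-enyl]-2-[(TBDPS-oxy)methyl]-5-[2-(TBS-oxy)ethyl]cyclohex-1-ene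
Conditions: Ac2O, pyridine, DMAP (cat.), CH2Cl2, rt
Reagents that add atoms: acetic anhydride, CC(=O)OC(C)=O
Why: DMAP-catalysed acetylation masks the two allylic alcohols for the side-chain oxidation and lets them leave together with the ester in the last step.

Step 13
Reactants: 20 diacetate
Product: 21 (3R,4S,5R,6S)-3,6-diacetoxy-4-(TBS-oxy)-1-[(E)-hept-1-enyl]-2-[(TBDPS-oxy)methyl]-5-(2-hydroxyethyl)cyclohex-1-ene
Conditions: PPTS (cat.), MeOH, rt
Reagents that add atoms: none
Why: Acid-catalysed methanolysis (selective desilylation) cleaves the unhindered primary TBS ether much faster than the flanked secondary TBS ether or the primary TBDPS ether.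

Step 14
Reactants: 21 primary alcohol; 22 ethyl 2-(triphenyl-λ5-phosphanylidene)propanoate
Product: 24 ethyl (2E)-4-[(3R,4S,5R,6S)-3,6-diacetoxy-4-(TBS-oxy)-1-[(E)-hept-1-enyl]-2-[(TBDPS-oxy)methyl]cyclohex-1-en-5-yl]-2-methylbut-2-enoate, via aldehyde 23 (not isolated)
Conditions: Dess–Martin periodinane, pyridine, CH2Cl2, 0 °C → rt; then 22, rt
Reagents that add atoms: none
Why: Dess–Martin oxidation gives the aldehyde, which the stabilised ylide converts in the same flask into the trisubstituted enoate with E geometry (Wittig reaction).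

Step 15
Reactants: 24 protected enoate
Product: 26 pestallic acid P, via desilylated diacetate ester 25 (not isolated)
Conditions: TBAF, AcOH, THF, rt → 40 °C; then LiOH, MeOH/H2O, rt; 1 M HCl to pH 4
Reagents that add atoms: lithium hydroxide, [Li+].[OH-]
Why: Fluoride cleaves both silyl ethers and hydroxide then hydrolyses the two acetates and the ethyl ester (saponification); no stereocentre is touched.

**Compound list**
1 | but-3-en-1-ol | C=CCCO | starting material
2 | tert-butyl(but-3-en-1-yloxy)dimethylsilane | C=CCCO[Si](C)(C)C(C)(C)C | intermediate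
3 | trichloroacetyl chloride | ClC(=O)C(Cl)(Cl)Cl | starting material
4 | dichloroketene | ClC(Cl)=C=O | intermediate
5 | rac-2,2-dichloro-3-[2-(TBS-oxy)ethyl]cyclobutan-1-one | O=C1CC(CCO[Si](C)(C)C(C)(C)C)C1(Cl)Cl | intermediate
6 | 3-[2-(TBS-oxy)ethyl]cyclobutan-1-one | O=C1CC(CCO[Si](C)(C)C(C)(C)C)C1 | intermediate
7 | prop-2-yn-1-ol | C#CCO | starting material
8 | tert-butyldiphenyl(prop-2-yn-1-yloxy)silane | C#CCO[Si](c1ccccc1)(c1ccccc1)C(C)(C)C | intermediate
9 | hept-1-yne | CCCCCC#C | starting material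
10 | chlorobis(cyclopentadienyl)[(E)-hept-1-enyl]zirconium | CCCCC/C=C/[Zr](Cl)(C1C=CC=C1)C1C=CC=C1 | intermediate
11 | (E)-1-iodohept-1-ene | CCCCC/C=C/I | intermediate
12 | tert-butyl{[(E)-dec-4-en-2-yn-1-yl]oxy}diphenylsilane | CCCCC/C=C/C#CCO[Si](c1ccccc1)(c1ccccc1)C(C)(C)C | intermediate
13 | (5S)-1-[(E)-hept-1-enyl]-2-[(TBDPS-oxy)methyl]-5-[2-(TBS-oxy)ethyl]cyclohex-1-en-3-one | CCCCC/C=C/C1=C(CO[Si](c2ccccc2)(c2ccccc2)C(C)(C)C)C(=O)C[C@H](CCO[Si](C)(C)C(C)(C)C)C1 | intermediate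
14 | (5S)-3-(TBS-oxy)-1-[(E)-hept-1-enyl]-2-[(TBDPS-oxy)methyl]-5-[2-(TBS-oxy)ethyl]cyclohexa-1,3-diene | CCCCC/C=C/C1=C(CO[Si](c2ccccc2)(c2ccccc2)C(C)(C)C)C(O[Si](C)(C)C(C)(C)C)=C[C@H](CCO[Si](C)(C)C(C)(C)C)C1 | intermediate
15 | (4S,5S)-4-(TBS-oxy)-1-[(E)-hept-1-enyl]-2-[(TBDPS-oxy)methyl]-5-[2-(TBS-oxy)ethyl]cyclohex-1-en-3-one | CCCCC/C=C/C1=C(CO[Si](c2ccccc2)(c2ccccc2)C(C)(C)C)C(=O)[C@@H](O[Si](C)(C)C(C)(C)C)[C@H](CCO[Si](C)(C)C(C)(C)C)C1 | intermediate
16 | (4S,5R)-4-(TBS-oxy)-3-(trimethylsilyloxy)-1-[(E)-hept-1-enyl]-2-[(TBDPS-oxy)methyl]-5-[2-(TBS-oxy)ethyl]cyclohexa-2,6-diene | CCCCC/C=C/C1=C[C@@H](CCO[Si](C)(C)C(C)(C)C)[C@H](O[Si](C)(C)C(C)(C)C)C(O[Si](C)(C)C)=C1CO[Si](c1ccccc1)(c1ccccc1)C(C)(C)C | intermediate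
17 | (4S,5R,6R)-4-(TBS-oxy)-6-hydroxy-1-[(E)-hept-1-enyl]-2-[(TBDPS-oxy)methyl]-5-[2-(TBS-oxy)ethyl]cyclohex-1-en-3-one (6-OH trans to the side chain) | CCCCC/C=C/C1=C(CO[Si](c2ccccc2)(c2ccccc2)C(C)(C)C)C(=O)[C@@H](O[Si](C)(C)C(C)(C)C)[C@H](CCO[Si](C)(C)C(C)(C)C)[C@H]1O | intermediate
18 | (4S,5S)-4-(TBS-oxy)-1-[(E)-hept-1-enyl]-2-[(TBDPS-oxy)methyl]-5-[2-(TBS-oxy)ethyl]cyclohex-1-ene-3,6-dione | CCCCC/C=C/C1=C(CO[Si](c2ccccc2)(c2ccccc2)C(C)(C)C)C(=O)[C@@H](O[Si](C)(C)C(C)(C)C)[C@H](CCO[Si](C)(C)C(C)(C)C)C1=O | intermediate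
19 | (3R,4S,5R,6S)-4-(TBS-oxy)-1-[(E)-hept-1-enyl]-2-[(TBDPS-oxy)methyl]-5-[2-(TBS-oxy)ethyl]cyclohex-1-ene-3,6-diol | CCCCC/C=C/C1=C(CO[Si](c2ccccc2)(c2ccccc2)C(C)(C)C)[C@@H](O)[C@@H](O[Si](C)(C)C(C)(C)C)[C@H](CCO[Si](C)(C)C(C)(C)C)[C@@H]1O | intermediate
20 | (3R,4S,5R,6S)-3,6-diacetoxy-4-(TBS-oxy)-1-[(E)-hept-1-enyl]-2-[(TBDPS-oxy)methyl]-5-[2-(TBS-oxy)ethyl]cyclohex-1-ene | CCCCC/C=C/C1=C(CO[Si](c2ccccc2)(c2ccccc2)C(C)(C)C)[C@@H](OC(C)=O)[C@@H](O[Si](C)(C)C(C)(C)C)[C@H](CCO[Si](C)(C)C(C)(C)C)[C@@H]1OC(C)=O | intermediate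
21 | (3R,4S,5R,6S)-3,6-diacetoxy-4-(TBS-oxy)-1-[(E)-hept-1-enyl]-2-[(TBDPS-oxy)methyl]-5-(2-hydroxyethyl)cyclohex-1-ene | CCCCC/C=C/C1=C(CO[Si](c2ccccc2)(c2ccccc2)C(C)(C)C)[C@@H](OC(C)=O)[C@@H](O[Si](C)(C)C(C)(C)C)[C@H](CCO)[C@@H]1OC(C)=O | intermediate
22 | ethyl 2-(triphenyl-λ5-phosphanylidene)propanoate | CCOC(=O)C(C)=P(c1ccccc1)(c1ccccc1)c1ccccc1 | starting material
23 | 2-[(3R,4S,5R,6S)-3,6-diacetoxy-4-(TBS-oxy)-1-[(E)-hept-1-enyl]-2-[(TBDPS-oxy)methyl]cyclohex-1-en-5-yl]acetaldehyde | CCCCC/C=C/C1=C(CO[Si](c2ccccc2)(c2ccccc2)C(C)(C)C)[C@@H](OC(C)=O)[C@@H](O[Si](C)(C)C(C)(C)C)[C@H](CC=O)[C@@H]1OC(C)=O | intermediate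
24 | ethyl (2E)-4-[(3R,4S,5R,6S)-3,6-diacetoxy-4-(TBS-oxy)-1-[(E)-hept-1-enyl]-2-[(TBDPS-oxy)methyl]cyclohex-1-en-5-yl]-2-methylbut-2-enoate | CCCCC/C=C/C1=C(CO[Si](c2ccccc2)(c2ccccc2)C(C)(C)C)[C@@H](OC(C)=O)[C@@H](O[Si](C)(C)C(C)(C)C)[C@H](C/C=C(\C)C(=O)OCC)[C@@H]1OC(C)=O | intermediate
25 | ethyl (2E)-4-[(3R,4S,5S,6S)-3,6-diacetoxy-4-hydroxy-1-[(E)-hept-1-enyl]-2-(hydroxymethyl)cyclohex-1-en-5-yl]-2-methylbut-2-enoate (same spatial arrangement as 24; the C5 descriptor changes with CIP priorities) | CCCCC/C=C/C1=C(CO)[C@@H](OC(C)=O)[C@@H](O)[C@H](C/C=C(\C)C(=O)OCC)[C@@H]1OC(C)=O | intermediate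
26 | pestallic acid P, (2E)-4-[(3R,4S,5R,6S)-1-[(E)-hept-1-enyl]-3,4,6-trihydroxy-2-(hydroxymethyl)cyclohex-1-en-5-yl]-2-methylbut-2-enoic acid | CCCCC/C=C/C1=C(CO)[C@@H](O)[C@@H](O)[C@H](C/C=C(\C)C(=O)O)[C@@H]1O | target

**Step count:** 15 steps in total. Longest linear sequence: 12 steps (1–3, then 7–15).

**Steps most likely to fail**

Step 7 (proposed new method). What may go wrong: the catalyst may discriminate poorly between the two enantiotopic C3–CH2 bonds, or alkyne oligomerisation may outrun insertion. The fallback sets out from 6 and 12 and uses known chemistry only. The achiral Ni(cod)2/PCy3 system (toluene, 100 °C), the established intermolecular alkyne insertion into 3-substituted cyclobutanones, should give the racemic enone F1. CBS reduction with (S)-Me-CBS and catecholborane (toluene, −78 °C) should then reduce both enantiomers under reagent control to the (3R)-carbinol. The (5S)-enone thus gives the cis allylic alcohol F2 and the (5R)-enone the trans allylic alcohol F3, which are diastereomers and separable on silica. MnO2 oxidation of F2 (CH2Cl2, rt) comes back to the route at 13.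

Step 9. What may go wrong: deprotonation at the chain allylic carbon C9 or at C4 instead of C6, or loss of silanolate from the CH2O group of the dienolate. The fallback removes the competing chain CH2 from the substrate and sets out from 8 and 6. Sonogashira coupling of 8 with vinyl bromide should give the pent-4-en-2-ynyl silyl ether F4. Ring expansion of 6 with F4 under the conditions of step 7 should give the vinyl enone F5. Rubottom oxidation as in step 8, through the TBS dienol ether F6, should give the 4-silyloxy vinyl enone F7. The sequence of step 9, through the TMS dienol ether F8, should then give the γ-hydroxy vinyl enone F9, in which only the ring C6–H is available. Cross-metathesis of F9 with hept-1-ene (second-generation Ru benzylidene catalyst, CH2Cl2, 40 °C) installs the pentyl terminus with E geometry and comes back to the route at 17.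

Step 10 (with its reduction in step 11). What may go wrong: β-elimination of the C4 silyloxy group and aromatisation of the enedione towards a quinone, or conjugate reduction by the hydride. The fallback avoids the enedione and sets out from 17. Mitsunobu inversion (PPh3, DIAD, 4-nitrobenzoic acid, toluene, 0 °C → rt) should give the 6-epi 4-nitrobenzoate F10. Methanolysis (K2CO3, MeOH, 0 °C) should give the cis γ-hydroxy enone F11. L-Selectride reduction of the single remaining ketone (THF, −78 °C), opposite the C4 silyloxy group, comes back to the route at 19.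

**Further compounds**
F1 | step 7 | racemic 1-[(E)-hept-1-enyl]-2-[(TBDPS-oxy)methyl]-5-[2-(TBS-oxy)ethyl]cyclohex-1-en-3-one | CCCCC/C=C/C1=C(CO[Si](c2ccccc2)(c2ccccc2)C(C)(C)C)C(=O)CC(CCO[Si](C)(C)C(C)(C)C)C1
F2 | step 7 | (3R,5S)-1-[(E)-hept-1-enyl]-2-[(TBDPS-oxy)methyl]-5-[2-(TBS-oxy)ethyl]cyclohex-1-en-3-ol (cis) | CCCCC/C=C/C1=C(CO[Si](c2ccccc2)(c2ccccc2)C(C)(C)C)[C@H](O)C[C@H](CCO[Si](C)(C)C(C)(C)C)C1
F3 | step 7 | (3R,5R)-1-[(E)-hept-1-enyl]-2-[(TBDPS-oxy)methyl]-5-[2-(TBS-oxy)ethyl]cyclohex-1-en-3-ol (trans) | CCCCC/C=C/C1=C(CO[Si](c2ccccc2)(c2ccccc2)C(C)(C)C)[C@H](O)C[C@@H](CCO[Si](C)(C)C(C)(C)C)C1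
F4 | step 9 | tert-butyl(pent-4-en-2-yn-1-yloxy)diphenylsilane | C=CC#CCO[Si](c1ccccc1)(c1ccccc1)C(C)(C)C
F5 | step 9 | (5S)-1-ethenyl-2-[(TBDPS-oxy)methyl]-5-[2-(TBS-oxy)ethyl]cyclohex-1-en-3-one | C=CC1=C(CO[Si](c2ccccc2)(c2ccccc2)C(C)(C)C)C(=O)C[C@H](CCO[Si](C)(C)C(C)(C)C)C1
F6 | step 9 | (5S)-3-(TBS-oxy)-1-ethenyl-2-[(TBDPS-oxy)methyl]-5-[2-(TBS-oxy)ethyl]cyclohexa-1,3-diene | C=CC1=C(CO[Si](c2ccccc2)(c2ccccc2)C(C)(C)C)C(O[Si](C)(C)C(C)(C)C)=C[C@H](CCO[Si](C)(C)C(C)(C)C)C1
F7 | step 9 | (4S,5S)-4-(TBS-oxy)-1-ethenyl-2-[(TBDPS-oxy)methyl]-5-[2-(TBS-oxy)ethyl]cyclohex-1-en-3-one | C=CC1=C(CO[Si](c2ccccc2)(c2ccccc2)C(C)(C)C)C(=O)[C@@H](O[Si](C)(C)C(C)(C)C)[C@H](CCO[Si](C)(C)C(C)(C)C)C1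
F8 | step 9 | (4S,5R)-4-(TBS-oxy)-3-(trimethylsilyloxy)-1-ethenyl-2-[(TBDPS-oxy)methyl]-5-[2-(TBS-oxy)ethyl]cyclohexa-2,6-diene | C=CC1=C[C@@H](CCO[Si](C)(C)C(C)(C)C)[C@H](O[Si](C)(C)C(C)(C)C)C(O[Si](C)(C)C)=C1CO[Si](c1ccccc1)(c1ccccc1)C(C)(C)C
F9 | step 9 | (4S,5R,6R)-4-(TBS-oxy)-6-hydroxy-1-ethenyl-2-[(TBDPS-oxy)methyl]-5-[2-(TBS-oxy)ethyl]cyclohex-1-en-3-one | C=CC1=C(CO[Si](c2ccccc2)(c2ccccc2)C(C)(C)C)C(=O)[C@@H](O[Si](C)(C)C(C)(C)C)[C@H](CCO[Si](C)(C)C(C)(C)C)[C@H]1O
F10 | step 10 | 4-(TBS-oxy)-1-[(E)-hept-1-enyl]-2-[(TBDPS-oxy)methyl]-5-[2-(TBS-oxy)ethyl]-3-oxocyclohex-1-en-6-yl 4-nitrobenzoate (ester cis to the side chain) | CCCCC/C=C/C1=C(CO[Si](c2ccccc2)(c2ccccc2)C(C)(C)C)C(=O)[C@@H](O[Si](C)(C)C(C)(C)C)[C@H](CCO[Si](C)(C)C(C)(C)C)[C@@H]1OC(=O)c1ccc(cc1)[N+](=O)[O-]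
F11 | step 10 | 4-(TBS-oxy)-6-hydroxy-1-[(E)-hept-1-enyl]-2-[(TBDPS-oxy)methyl]-5-[2-(TBS-oxy)ethyl]cyclohex-1-en-3-one (6-OH cis to the side chain) | CCCCC/C=C/C1=C(CO[Si](c2ccccc2)(c2ccccc2)C(C)(C)C)C(=O)[C@@H](O[Si](C)(C)C(C)(C)C)[C@H](CCO[Si](C)(C)C(C)(C)C)[C@@H]1O
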